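# Proposed total synthesis of the target by de novo construction of the inner resorcinol ring

## Analysis of the target

The target (50) is a resveratrol tetramer whose eight stereocentres all sit in three five-membered oxygen rings. These are an inner 2,3-dihydrobenzofuran (2S,3S, trans), an oxolane (2R,3S,4R,5S: 2,3-trans, 3,4-cis, 4,5-trans) and an outer 2,3-dihydrobenzofuran (2R,3R, trans). The oxolane is joined through its C3 to C4 of the inner ring, and the outer ring is joined through its C5 to C3 of the inner ring. As the structure is written, the outer benzo ring carries its free hydroxyl at C7, next to the ring oxygen on C7a, so it is a 3,4-dioxygenated unit, whereas the inner benzo ring is a resorcinol. The two dihydrobenzofurans have opposite absolute sense, so no single chiral reagent serves both. The 3,4-cis pair of aryl groups in the oxolane is the sterically less favoured arrangement. Every stereocentre is benzylic, and six are benzylic ether carbons whose aryl group has a para oxygen; with ten free phenols this makes the molecule prone to acid-induced ionisation and epimerisation. The structural feature on which the plan rests is the inner benzo ring: oxygens on C7a and C6, carbon substituents on the adjacent C3a and C4, and C5 and C7 unsubstituted. Substitution on a preformed resorcinol cannot tell C3a from C5 or C7, so this ring is built rather than substituted.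

## Retrosynthetic reasoning

**Phenol protection.** Target 50 is taken back to its decabenzyl ether 49. Benzyl is chosen for all ten phenols because it falls off under neutral hydrogenolysis; demethylation with a boron halide would put strong Lewis acid on six ionisable benzylic ether carbons.

**Oxolane C–O bond.** Ether 49 is opened at one benzylic C–O bond of the oxolane to the 1,4-diol 48. A para-alkoxybenzylic carbinol ionises under mild acid and the other hydroxyl closes the ring at once. The forward step must place each aryl group trans to its ring neighbour.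

**Oxolane C2–aryl and C5–aryl bonds.** Diol 48 is cut at both carbinol–aryl bonds. One cut leads to lactol 47 and Grignard reagent 43; the second leads through alcohol 44 to aldehyde 42 and the same reagent 43. Both 4-oxygenated aryl groups thus come from one commercial reagent, and the two carbons they join are simply the ends of a four-carbon chain.

**Oxolane C3–C4 bond.** Aldehyde 42 is traced to the N-methoxy-N-methylamide 41, and 41 is cut at the bond between the two aryl-bearing carbons into allylic carbonate 37 and active ester 39. This is the only bond in the oxolane whose two ends are both stereocentres without a heteroatom. The forward reaction, an iridium/isothiourea allylic substitution, must set both centres (the cis pair) under catalyst control, independently of the stereocentres already present.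

**Two-carbon extension.** Carbonate 37 goes back through alcohol 36 and ester 35 to aldehyde 33, and 33 to its diethyl acetal 32. The acetal carbon of 32 is the future oxolane C3 and is already attached to C4 of the inner ring.

**Outer dihydrobenzofuran.** Compound 32 is cut at O1–C2 and C2–C3 of the outer ring into the carbonate 27 (precursor of o-quinone methide 31) and the chiral sulfonium salt 29. Carbonate 27 comes from diol 26, which comes from salicylaldehyde 23 and aryl bromide 24. Aldehyde 23 comes from phenol 22 by ortho-formylation, for which only one ortho position is free. Phenol 22 is unmasked from the allyl ether 21. The allyl group is the one protecting group that must be removed alone, and it is removed before any other alkene enters the molecule.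

**Inner dihydrobenzofuran.** Compound 21 is cut in the same way at O1–C2 and C2–C3 into carbonate 15 (precursor of o-quinone methide 20) and the antipodal salt 18. Carbonate 15 comes from diol 14, ketone 13 and the dihydroxybenzophenone 12. The ketone carbon of 12 becomes C3, the hydrogen-bonded hydroxyl becomes O1 and the free hydroxyl becomes the C6 oxygen.

**Inner benzo ring (key disconnection).** Benzophenone 12 is cut at two ring bonds, C3a–C7a and C4–C5 in target numbering, into ynone 7 and diene 10. A cycloaddition is chosen here because it fixes the acyl carbon between the new hydroxyl and the acetal-bearing carbon by the polarity of the two partners; no directing effect on a finished arene is needed.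

**Precursors.** Ynone 7 is cut at the carbinol–alkyne bond to aldehyde 3 and alkyne 4; aldehyde 3 comes from 1 by two etherifications. Diene 10 comes from keto ester 8 by two silylations.

## Alternatives that were turned down

**Alternative 1:** The inner dihydrofuran ring is closed last.
- Disconnection: O1–C2 and C2–C3 of the inner ring. The precursor is a phenolic benzhydryl sulfone that already carries the finished oxolane on the neighbouring ring carbon and the finished outer ring on the benzhydryl aryl group.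
- Forward key step: Cs2CO3 expels sulfinate; the o-quinone methide takes up a 4-methoxybenzylide at its exocyclic carbon and the phenoxide displaces the sulfide, giving the deca-O-methyl derivative of the target (A1).
- For it: the three ring systems are made on small pieces and only one bond-forming operation is run on the full skeleton. The annulation is the same trans-selective reaction that the chosen route uses twice.
- Against it:
  - It does not say how a resorcinol with two adjacent carbon substituents is obtained; the precursor still needs the oxolane carbon next to the benzhydryl carbon.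
  - The quinone methide carbon would lie beside a tetraaryl oxolane, the most hindered setting possible for the ylide. Six existing stereocentres would meet a chiral ylide, so a mismatched pairing is possible at the last C–C bond.
  - A1 is a decamethyl ether. Its demethylation needs a boron halide in the presence of six para-oxygenated benzylic ether carbons.
- Comparison: Alternative 1 is stronger in convergence and in longest linear sequence. The chosen strategy offers the arene pattern by construction, runs the annulation early on a small substrate, and ends with a neutral deprotection.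

**Alternative 2:** The oxolane is made first by ring expansion of a donor–acceptor cyclopropane.
- Disconnection: O1–C5 of a 4,5-dihydrofuran, back to an aryl cyclopropyl ketone.
- Forward key step: Sc(O3SCF3)3 opens the cyclopropane bond between the anisyl-bearing and the acyl-bearing carbon and the ketone oxygen closes on the anisyl carbon, giving dihydrofuran A2.
- For it: the whole tetraaryl carbon skeleton of the oxolane appears in one step, far shorter than the ten steps spent on the oxolane here. The mesylates also keep one resorcinol ring from Friedel–Crafts capture of the benzylic cation.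
- Against it:
  - The ring opens through a benzylic cation, so the configuration at that carbon is not carried over but reset.
  - The enol ether of A2 must then be reduced to set C2 and C3. Hydrogen delivered anti to the C4 aryl group would give the needed 3,4-cis pair but a 2,3-cis pair, so one centre must be corrected afterwards.
  - The cyclopropane is tetrasubstituted; it needs an aryl(acyl)carbene to add enantioselectively to a 1,2-diarylethene, a slow alkene class for such carbenes.
  - The inner dihydrobenzofuran must still be grown on a finished resorcinol ring ortho to the oxolane, where the 2- and 4-positions compete.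
  - The methyl ethers again call for a Lewis-acid endgame.
- Comparison: Alternative 2 is clearly stronger in step economy for the oxolane. The chosen strategy offers an unambiguous arene pattern, catalyst control over the 3,4-cis pair, and no Lewis acid after the oxolane exists.

**Alternative 3:** Both carbon arms are placed on a bought arene by aryne insertion.
- Disconnection: the C3a–acyl bond and the C4–CH2 bond of the inner benzo ring.
- Forward key step: CsF releases 3,5-dimethoxybenzyne (A4), which inserts into the ketone–methylene bond of keto ester A5. The enolate carbon adds to the aryne carbon remote from the methoxy group and the aryl anion then attacks the ketone, giving keto ester A3.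
- For it: one operation gives the same adjacent carbon–carbon pattern; the flanking methoxy group directs the regiochemistry; and the acetic ester arm is a handle for enolate chemistry at the future oxolane C3. In directness it is stronger than a cycloaddition followed by aromatisation.
- Against it:
  - The silyl triflate precursor of A4 takes several steps of its own.
  - No ring is formed.
  - Both ring oxygens arrive as methyl ethers. The one that must become O1 needs a selective demethylation next to the ketone, and the rest force the same boron-halide endgame.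
  - The ester arm has one carbon more than the acetal and is at the wrong oxidation level for the allylic substitution used here.
- Comparison: Alternative 3 is shorter to the benzophenone. The chosen strategy delivers the two phenols already differentiated (one hydrogen-bonded, one free), an aldehyde-level arm, and freedom to choose benzyl protection throughout.

Key step: step 7

## Remarks before the steps

- Assumption: the (1R,4R,5R)-sulfonium ylide is taken to add with the facial sense that leads to the (2S,3S) ring and its antipode to the (2R,3R) ring, and in step 24 the catalyst antipodes are those that set 2R and 3S. Should any sense prove opposite, the antipodal reagent is used and nothing else changes.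
- Abbreviations: Bn = benzyl; allyl = prop-2-en-1-yl.
- P = the (2S,3S)-6-(benzyloxy)-2-[4-(benzyloxy)phenyl]-4-(diethoxymethyl)-2,3-dihydro-1-benzofuran-3-yl group.
- Q = the (2S,3S)-6-(benzyloxy)-2-[4-(benzyloxy)phenyl]-3-{(2R,3R)-7-(benzyloxy)-2-[4-(benzyloxy)phenyl]-3-[3,5-bis(benzyloxy)phenyl]-2,3-dihydro-1-benzofuran-5-yl}-2,3-dihydro-1-benzofuran-4-yl group.

## Route

Step 1
Reactants: 1 3,4-dihydroxybenzaldehyde
Product: 2 4-(allyloxy)-3-hydroxybenzaldehyde
Conditions: allyl bromide (1.0 equiv), NaHCO3, NaI (cat.), DMF, 40 °C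
Reagents that add atoms: allyl bromide, C=CCBr
Why: Williamson etherification; the 4-hydroxyl, para to the formyl group, is the more acidic and should be alkylated alone with one equivalent of weak base.

Step 2
Reactants: 2 4-(allyloxy)-3-hydroxybenzaldehyde
Product: 3 4-(allyloxy)-3-(benzyloxy)benzaldehyde
Conditions: BnBr, K2CO3, DMF, rt
Reagents that add atoms: benzyl bromide, BrCc1ccccc1
Why: Williamson etherification of the remaining phenol; the two ring oxygens are now differentiated (allyl for the future outer-ring oxygen, benzyl for the future C7 hydroxyl).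

Step 3
Reactants: 4 3,3-diethoxyprop-1-yne; 3 4-(allyloxy)-3-(benzyloxy)benzaldehyde
Product: 6 rac-1-[4-(allyloxy)-3-(benzyloxy)phenyl]-4,4-diethoxybut-2-yn-1-ol, via lithium acetylide 5 (not isolated)
Conditions: n-BuLi, THF, −78 °C; then 3, −78 → 0 °C; NH4Cl (aq)
Reagents that add atoms: none
Why: 1,2-addition of a lithium acetylide to an aryl aldehyde; the carbinol centre is racemic and is removed in step 4.

Step 4
Reactants: 6 rac-1-[4-(allyloxy)-3-(benzyloxy)phenyl]-4,4-diethoxybut-2-yn-1-ol
Product: 7 1-[4-(allyloxy)-3-(benzyloxy)phenyl]-4,4-diethoxybut-2-yn-1-one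
Conditions: MnO2, CH2Cl2, rt
Reagents that add atoms: none
Why: MnO2 oxidation of a benzylic and propargylic alcohol; neutral conditions leave the acetal, the allyl ether and the benzyl ether untouched.

Step 5
Reactants: 8 methyl acetoacetate
Product: 9 methyl 3-(trimethylsilyloxy)but-2-enoate
Conditions: Me3SiCl, Et3N, hexane, rt
Reagents that add atoms: chlorotrimethylsilane, C[Si](C)(C)Cl
Why: O-silylation of the enol of a β-keto ester; the alkene geometry is immaterial for step 6.

Step 6
Reactants: 9 methyl 3-(trimethylsilyloxy)but-2-enoate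
Product: 10 1-methoxy-1,3-bis(trimethylsilyloxy)buta-1,3-diene
Conditions: LiN(i-Pr)2, THF, −78 °C; then Me3SiCl; distilled and used at once
Reagents that add atoms: chlorotrimethylsilane, C[Si](C)(C)Cl
Why: γ-deprotonation to the dienolate and O-silylation give the ketene-acetal diene, a standard preparation of 1,3-bis(silyloxy)dienes.

Step 7
Reactants: 7 1-[4-(allyloxy)-3-(benzyloxy)phenyl]-4,4-diethoxybut-2-yn-1-one; 10 1-methoxy-1,3-bis(trimethylsilyloxy)buta-1,3-diene
Product: 12 [4-(allyloxy)-3-(benzyloxy)phenyl][2-(diethoxymethyl)-4,6-dihydroxyphenyl]methanone, via cycloadduct 11 (not isolated)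
Conditions: 10 (1.5 equiv), toluene, rt → 60 °C, no Lewis acid; then MeOH, K2CO3 (cat.), rt
Reagents that add atoms: none
Why: The electron-rich diene 10 and the electron-poor alkyne of 7 should combine in a normal-demand Diels–Alder cycloaddition, concerted but asynchronous, with bond formation leading between the CH2 terminus of the diene and the β-carbon of the ynone. This gives cyclohexa-1,4-diene 11, in which the ketene-acetal carbon is bonded to the acyl-bearing carbon. Catalytic base in methanol then removes methanol across the ring (the ring CH2 is vinylogous to the ketone) and cleaves both silyl ethers, so that 11 aromatises to resorcinol 12. The closest known reaction type is the cycloaddition and aromatisation of 1-alkoxy-1,3-bis(silyloxy)dienes and related 1,3-dioxygenated dienes with alkynoates and alkynyl ketones to resorcinol derivatives. The one new ring closes in cycloaddition mode: the two ring bonds (C3a–C7a and C4–C5 in target numbering) form in a single suprafacial event, not by substitution on an existing arene. No stereocentre survives, since the one in 11 is lost on aromatisation. The step needs regioselectivity and the [4+2] pathway; the first is secured by the matched polarisation of the two partners, which puts the acyl group between the new hydroxyl and the acetal carbon, and the second by leaving out any Lewis acid, which keeps the partners off the conjugate-addition and aldol path and spares the acetal. In 12 the hydroxyl beside the ketone is hydrogen-bonded and the other is free, which is what step 8 uses.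

Step 8
Reactants: 12 [4-(allyloxy)-3-(benzyloxy)phenyl][2-(diethoxymethyl)-4,6-dihydroxyphenyl]methanone
Product: 13 [4-(allyloxy)-3-(benzyloxy)phenyl][4-(benzyloxy)-2-(diethoxymethyl)-6-hydroxyphenyl]methanone
Conditions: BnBr (1.05 equiv), K2CO3, acetone, rt → 40 °C
Reagents that add atoms: benzyl bromide, BrCc1ccccc1
Why: Williamson etherification; the hydroxyl para to the ketone is the more acidic and is not tied up in a hydrogen bond, so it should be benzylated alone.

Step 9
Reactants: 13 [4-(allyloxy)-3-(benzyloxy)phenyl][4-(benzyloxy)-2-(diethoxymethyl)-6-hydroxyphenyl]methanone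
Product: 14 rac-2-{[4-(allyloxy)-3-(benzyloxy)phenyl](hydroxy)methyl}-5-(benzyloxy)-3-(diethoxymethyl)phenol
Conditions: NaBH4, THF/MeOH, 0 °C → rt
Reagents that add atoms: none
Why: Hydride reduction of a diaryl ketone; the new centre is racemic and is erased when the o-quinone methide forms in step 12.

Step 10
Reactants: 14 rac-2-{[4-(allyloxy)-3-(benzyloxy)phenyl](hydroxy)methyl}-5-(benzyloxy)-3-(diethoxymethyl)phenol
Product: 15 rac-2-{[4-(allyloxy)-3-(benzyloxy)phenyl](hydroxy)methyl}-5-(benzyloxy)-3-(diethoxymethyl)phenyl tert-butyl carbonate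
Conditions: Boc2O (1.05 equiv), i-Pr2NEt, DMAP (cat.), CH2Cl2, 0 °C
Reagents that add atoms: di-tert-butyl dicarbonate, CC(C)(C)OC(=O)OC(=O)OC(C)(C)C
Why: O-acylation of the phenol, which is far more acidic than the hindered diaryl carbinol; without an alkoxide the carbonate should stay on the phenol and the compound should be isolable.

Step 11
Reactants: 16 (1R,4R,5R)-isothiocineole; 17 1-(benzyloxy)-4-(bromomethyl)benzene
Product: 18 (1R,4R,5R)-6-[4-(benzyloxy)benzyl]-4,7,7-trimethyl-6-thiabicyclo[3.2.1]octan-6-ium tetrafluoroborate (benzyl group exo)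
Conditions: NaBF4, CH2Cl2/H2O, rt
Reagents that add atoms: sodium tetrafluoroborate, [Na+].F[B-](F)(F)F
Why: S-alkylation of a sulfide by a benzylic bromide with anion exchange; the less hindered exo lone pair should be alkylated, giving one diastereomer at sulfur.

Step 12
Reactants: 15 rac-2-{[4-(allyloxy)-3-(benzyloxy)phenyl](hydroxy)methyl}-5-(benzyloxy)-3-(diethoxymethyl)phenyl tert-butyl carbonate; 18 (1R,4R,5R)-6-[4-(benzyloxy)benzyl]-4,7,7-trimethyl-6-thiabicyclo[3.2.1]octan-6-ium tetrafluoroborate
Product: 21 (2S,3S)-3-[4-(allyloxy)-3-(benzyloxy)phenyl]-6-(benzyloxy)-2-[4-(benzyloxy)phenyl]-4-(diethoxymethyl)-2,3-dihydro-1-benzofuran, via sulfonium ylide 19 (not isolated), via o-quinone methide 20 (not isolated)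
Conditions: 18 (1.3 equiv), KN(SiMe3)2 (2.4 equiv), THF, −78 °C; then 15; −78 → 0 °C
Reagents that add atoms: none
Why: Sulfur-ylide [4+1] annulation of an o-quinone methide: the alkoxide of 15 takes over the carbonate group and the phenoxide expels tert-butyl carbonate to give 20 under base, so the acetal is never exposed to acid. Ylide 19 adds to the exocyclic carbon and the phenoxide displaces the sulfide with inversion, closing the ring with the two aryl groups trans. The bicyclic sulfide leaves one face of the ylide carbon open, which sets C2, and the trans closure then sets C3.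

Step 13
Reactants: 21 (2S,3S)-3-[4-(allyloxy)-3-(benzyloxy)phenyl]-6-(benzyloxy)-2-[4-(benzyloxy)phenyl]-4-(diethoxymethyl)-2,3-dihydro-1-benzofuran
Product: 22 2-(benzyloxy)-4-P-phenol
Conditions: Pd(PPh3)4 (5 mol %), morpholine, THF, rt
Reagents that add atoms: none
Why: Palladium-catalysed allyl transfer to an amine (Tsuji–Trost type deallylation); benzyl ethers, the acetal and the benzylic ring ether are inert to it.

Step 14
Reactants: 22 2-(benzyloxy)-4-P-phenol
Product: 23 3-(benzyloxy)-2-hydroxy-5-P-benzaldehyde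
Conditions: MgCl2, Et3N, (CH2O)n, MeCN, 80 °C; NH4Cl (aq) work-up
Reagents that add atoms: formaldehyde (as paraformaldehyde), C=O
Why: Magnesium-mediated ortho-formylation of a phenol (Casnati–Skattebøl reaction); only one position ortho to the hydroxyl is free, so the regiochemistry is fixed, and the basic medium keeps the acetal.

Step 15
Reactants: 24 1,3-bis(benzyloxy)-5-bromobenzene; 23 3-(benzyloxy)-2-hydroxy-5-P-benzaldehyde
Product: 26 2-(benzyloxy)-6-{[3,5-bis(benzyloxy)phenyl](hydroxy)methyl}-4-P-phenol (both carbinol epimers), via aryl Grignard reagent 25 (not isolated)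
Conditions: Mg, THF, 40 °C; then 23 (0.4 equiv), 0 °C → rt; NH4Cl (aq)
Reagents that add atoms: none
Why: Grignard addition to a salicylaldehyde; the first equivalent deprotonates the phenol and the second adds. The carbinol configuration does not matter because it is erased in step 18.

Step 16
Reactants: 26 2-(benzyloxy)-6-{[3,5-bis(benzyloxy)phenyl](hydroxy)methyl}-4-P-phenol
Product: 27 2-(benzyloxy)-6-{[3,5-bis(benzyloxy)phenyl](hydroxy)methyl}-4-P-phenyl tert-butyl carbonate
Conditions: Boc2O (1.05 equiv), i-Pr2NEt, DMAP (cat.), CH2Cl2, 0 °C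
Reagents that add atoms: di-tert-butyl dicarbonate, CC(C)(C)OC(=O)OC(=O)OC(C)(C)C
Why: Selective O-acylation of the phenol, as in step 10.

Step 17
Reactants: 28 (1S,4S,5S)-isothiocineole; 17 1-(benzyloxy)-4-(bromomethyl)benzene
Product: 29 (1S,4S,5S)-6-[4-(benzyloxy)benzyl]-4,7,7-trimethyl-6-thiabicyclo[3.2.1]octan-6-ium tetrafluoroborate (benzyl group exo)
Conditions: NaBF4, CH2Cl2/H2O, rt
Reagents that add atoms: sodium tetrafluoroborate, [Na+].F[B-](F)(F)F
Why: S-alkylation as in step 11, with the antipodal sulfide.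

Step 18
Reactants: 27 2-(benzyloxy)-6-{[3,5-bis(benzyloxy)phenyl](hydroxy)methyl}-4-P-phenyl tert-butyl carbonate; 29 (1S,4S,5S)-6-[4-(benzyloxy)benzyl]-4,7,7-trimethyl-6-thiabicyclo[3.2.1]octan-6-ium tetrafluoroborate
Product: 32 Q-carbaldehyde diethyl acetal, via sulfonium ylide 30 (not isolated), via o-quinone methide 31 (not isolated)
Conditions: 29 (1.3 equiv), KN(SiMe3)2 (2.4 equiv), THF, −78 °C; then 27; −78 → 0 °C
Reagents that add atoms: none
Why: The same sulfur-ylide [4+1] annulation as in step 12, now with the antipodal ylide, which should give the (2R,3R) trans ring. The new ring is meta to the inner C3 on the linking arene, far from the existing centres, so the reagent should control the outcome.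

Step 19
Reactants: 32 Q-carbaldehyde diethyl acetal
Product: 33 Q-carbaldehyde
Conditions: pyridinium p-toluenesulfonate, acetone/H2O, 50 °C
Reagents that add atoms: water, O
Why: Mild acid hydrolysis of an acetal; the benzylic ring ethers carry O-benzylated aryl groups and should not ionise under so weak an acid.

Step 20
Reactants: 33 Q-carbaldehyde; 34 triethyl phosphonoacetate
Product: 35 ethyl (E)-3-Q-prop-2-enoate
Conditions: NaH, THF, 0 °C → rt
Reagents that add atoms: none
Why: Horner–Wadsworth–Emmons olefination, E-selective with a stabilised phosphonate.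

Step 21
Reactants: 35 ethyl (E)-3-Q-prop-2-enoate
Product: 36 (E)-3-Q-prop-2-en-1-ol
Conditions: i-Bu2AlH (2.2 equiv), CH2Cl2, −78 °C
Reagents that add atoms: none
Why: 1,2-reduction of an unsaturated ester by an aluminium hydride; the alkene geometry is retained.

Step 22
Reactants: 36 (E)-3-Q-prop-2-en-1-ol
Product: 37 tert-butyl (E)-3-Q-prop-2-en-1-yl carbonate
Conditions: Boc2O, Bu4NHSO4 (cat.), NaOH (aq), CH2Cl2, 0 °C → rt
Reagents that add atoms: di-tert-butyl dicarbonate, CC(C)(C)OC(=O)OC(=O)OC(C)(C)C
Why: Carbonate formation from a primary allylic alcohol under phase transfer; the tert-butyl carbonate is the leaving group for step 24 and releases a base that does not attack active esters.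

Step 23
Reactants: 38 [3,5-bis(benzyloxy)phenyl]acetic acid
Product: 39 pentafluorophenyl [3,5-bis(benzyloxy)phenyl]acetate
Conditions: C6F5OH, N,N'-dicyclohexylcarbodiimide, CH2Cl2, 0 °C → rt
Reagents that add atoms: pentafluorophenol, Oc1c(F)c(F)c(F)c(F)c1F
Why: Carbodiimide esterification to an active ester, the acyl donor needed for isothiourea catalysis.

Step 24
Reactants: 37 tert-butyl (E)-3-Q-prop-2-en-1-yl carbonate; 39 pentafluorophenyl [3,5-bis(benzyloxy)phenyl]acetate
Product: 41 (2R,3S)-2-[3,5-bis(benzyloxy)phenyl]-N-methoxy-N-methyl-3-Q-pent-4-enamide, via pentafluorophenyl ester 40 (not isolated)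
Conditions: [Ir(cod)Cl]2 (2 mol %) and O,O'-(1,1'-binaphthyl-2,2'-diyl) N,N-bis(1-phenylethyl)phosphoramidite (4 mol %, cyclometalated; antipode that sets C3 as S), benzotetramisole (10 mol %; antipode that sets C2 as R), i-Pr2NEt, THF, rt; then MeNHOMe·HCl, i-Pr2NEt
Reagents that add atoms: N,O-dimethylhydroxylamine hydrochloride, CNOC.Cl
Why: Iridium-catalysed branched-selective allylic substitution run together with isothiourea (Lewis base) catalysis: the ammonium enolate formed from 39 attacks the substituted terminus of the allyliridium intermediate and the pentafluorophenoxide turns the isothiourea over. The iridium complex sets the allylic centre (oxolane C3) and the isothiourea sets the enolate centre (oxolane C4), each independently, so the cis-related pair is chosen by the catalyst antipodes. Aminolysis of 40 in the same flask gives the stable amide.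

Step 25
Reactants: 41 (2R,3S)-2-[3,5-bis(benzyloxy)phenyl]-N-methoxy-N-methyl-3-Q-pent-4-enamide
Product: 42 (2R,3S)-2-[3,5-bis(benzyloxy)phenyl]-3-Q-pent-4-enal
Conditions: i-Bu2AlH, THF, −78 °C; cold aqueous tartrate work-up; used crude
Reagents that add atoms: none
Why: Reduction of an N-methoxy-N-methylamide stops at the aldehyde because the chelated tetrahedral intermediate survives until work-up; using the aldehyde cold and crude guards the α-aryl centre against enolisation.

Step 26
Reactants: 42 (2R,3S)-2-[3,5-bis(benzyloxy)phenyl]-3-Q-pent-4-enal; 43 [4-(benzyloxy)phenyl]magnesium bromide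
Product: 44 (1S,2R,3S)-1-[4-(benzyloxy)phenyl]-2-[3,5-bis(benzyloxy)phenyl]-3-Q-pent-4-en-1-ol
Conditions: 43 (1.2 equiv), THF, −78 °C; NH4Cl (aq)
Reagents that add atoms: none
Why: Grignard addition to an α-aryl aldehyde; attack anti to the α-aryl group (polar 1,2-induction model) should favour the drawn carbinol. The configuration at this carbon is finally settled at ring closure in step 29.

Step 27
Reactants: 44 (1S,2R,3S)-1-[4-(benzyloxy)phenyl]-2-[3,5-bis(benzyloxy)phenyl]-3-Q-pent-4-en-1-ol
Product: 47 (3S,4R,5S)-5-[4-(benzyloxy)phenyl]-4-[3,5-bis(benzyloxy)phenyl]-3-Q-oxolan-2-ol (both anomers), via triol 45 (not isolated), via hydroxy aldehyde 46 (not isolated)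
Conditions: OsO4 (2 mol %), NaIO4 (4 equiv), 2,6-lutidine, dioxane/H2O, rt
Reagents that add atoms: sodium periodate (oxygen source through OsO4), [Na+].[O-]I(=O)(=O)=O; water, O
Why: Lemieux–Johnson cleavage of the terminal alkene; the aldehyde is trapped at once by the γ-hydroxyl as a lactol, which shields the α-aryl centre from enolisation.

Step 28
Reactants: 47 (3S,4R,5S)-5-[4-(benzyloxy)phenyl]-4-[3,5-bis(benzyloxy)phenyl]-3-Q-oxolan-2-ol; 43 [4-(benzyloxy)phenyl]magnesium bromide
Product: 48 (1R,2S,3R,4S)-1,4-bis[4-(benzyloxy)phenyl]-3-[3,5-bis(benzyloxy)phenyl]-2-Q-butane-1,4-diol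
Conditions: 43 (3 equiv), THF, 0 °C → rt; NH4Cl (aq)
Reagents that add atoms: none
Why: Grignard addition to the open hydroxy-aldehyde form of a lactol; the first equivalent deprotonates and opens the lactol. Attack anti to the α-aryl group should again favour the drawn carbinol.

Step 29
Reactants: 48 (1R,2S,3R,4S)-1,4-bis[4-(benzyloxy)phenyl]-3-[3,5-bis(benzyloxy)phenyl]-2-Q-butane-1,4-diol
Product: 49 (2R,3S,4R,5S)-2,5-bis[4-(benzyloxy)phenyl]-4-[3,5-bis(benzyloxy)phenyl]-3-Q-oxolane
Conditions: camphorsulfonic acid (10 mol %), 4 Å molecular sieves, CH2Cl2, 0 °C, short contact time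
Reagents that add atoms: none
Why: Acid-catalysed cyclodehydration of a 1,4-diaryl-1,4-diol (SN1 through a para-alkoxybenzylic cation), the usual closure of 2,5-diaryloxolane lignans. The cation keeps the hydrogen of the neighbouring carbon in its plane to avoid allylic strain, so the tethered hydroxyl attacks the face that puts the aryl group trans to its ring neighbour. A carbinol of the wrong configuration is corrected when that carbon is the one that ionises.

Step 30
Reactants: 49 (2R,3S,4R,5S)-2,5-bis[4-(benzyloxy)phenyl]-4-[3,5-bis(benzyloxy)phenyl]-3-Q-oxolane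
Product: 50 target
Conditions: H2 (1 atm), Pd/C (10% Pd on carbon), EtOAc/MeOH, rt, monitored closely
Reagents that add atoms: none
Why: Hydrogenolysis of ten benzyl aryl ethers under neutral conditions; benzyl aryl ethers cleave much faster than the dialkyl-type benzylic C–O bonds of the three rings, and no acid touches the free phenols.

## Compound list

1 | 3,4-dihydroxybenzaldehyde | O=Cc1ccc(O)c(O)c1 | starting material
2 | 4-(allyloxy)-3-hydroxybenzaldehyde | O=Cc1ccc(OCC=C)c(O)c1 | intermediate
3 | 4-(allyloxy)-3-(benzyloxy)benzaldehyde | O=Cc1ccc(OCC=C)c(OCc2ccccc2)c1 | intermediate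
4 | 3,3-diethoxyprop-1-yne | CCOC(OCC)C#C | starting material
5 | (3,3-diethoxyprop-1-yn-1-yl)lithium | CCOC(OCC)C#C[Li] | intermediate (not isolated)
6 | rac-1-[4-(allyloxy)-3-(benzyloxy)phenyl]-4,4-diethoxybut-2-yn-1-ol | CCOC(OCC)C#CC(O)c1ccc(OCC=C)c(OCc2ccccc2)c1 | intermediate
7 | 1-[4-(allyloxy)-3-(benzyloxy)phenyl]-4,4-diethoxybut-2-yn-1-one | CCOC(OCC)C#CC(=O)c1ccc(OCC=C)c(OCc2ccccc2)c1 | intermediate
8 | methyl acetoacetate | COC(=O)CC(C)=O | starting material
9 | methyl 3-(trimethylsilyloxy)but-2-enoate (E/Z mixture) | COC(=O)C=C(C)O[Si](C)(C)C | intermediate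
10 | 1-methoxy-1,3-bis(trimethylsilyloxy)buta-1,3-diene (ketene-acetal geometry immaterial) | COC(O[Si](C)(C)C)=CC(=C)O[Si](C)(C)C | intermediate
11 | rac-[4-(allyloxy)-3-(benzyloxy)phenyl][2-(diethoxymethyl)-6-methoxy-4,6-bis(trimethylsilyloxy)cyclohexa-1,4-dien-1-yl]methanone | COC1(O[Si](C)(C)C)C=C(O[Si](C)(C)C)CC(C(OCC)OCC)=C1C(=O)c1ccc(OCC=C)c(OCc2ccccc2)c1 | intermediate (not isolated)
12 | [4-(allyloxy)-3-(benzyloxy)phenyl][2-(diethoxymethyl)-4,6-dihydroxyphenyl]methanone | CCOC(OCC)c1cc(O)cc(O)c1C(=O)c1ccc(OCC=C)c(OCc2ccccc2)c1 | intermediate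
13 | [4-(allyloxy)-3-(benzyloxy)phenyl][4-(benzyloxy)-2-(diethoxymethyl)-6-hydroxyphenyl]methanone | CCOC(OCC)c1cc(OCc2ccccc2)cc(O)c1C(=O)c1ccc(OCC=C)c(OCc2ccccc2)c1 | intermediate
14 | rac-2-{[4-(allyloxy)-3-(benzyloxy)phenyl](hydroxy)methyl}-5-(benzyloxy)-3-(diethoxymethyl)phenol | CCOC(OCC)c1cc(OCc2ccccc2)cc(O)c1C(O)c1ccc(OCC=C)c(OCc2ccccc2)c1 | intermediate
15 | rac-2-{[4-(allyloxy)-3-(benzyloxy)phenyl](hydroxy)methyl}-5-(benzyloxy)-3-(diethoxymethyl)phenyl tert-butyl carbonate | CCOC(OCC)c1cc(OCc2ccccc2)cc(OC(=O)OC(C)(C)C)c1C(O)c1ccc(OCC=C)c(OCc2ccccc2)c1 | intermediate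
16 | (1R,4R,5R)-4,7,7-trimethyl-6-thiabicyclo[3.2.1]octane (isothiocineole) | C[C@@H]1CC[C@@H]2C[C@H]1SC2(C)C | starting material
17 | 1-(benzyloxy)-4-(bromomethyl)benzene | BrCc1ccc(OCc2ccccc2)cc1 | starting material
18 | (1R,4R,5R)-6-[4-(benzyloxy)benzyl]-4,7,7-trimethyl-6-thiabicyclo[3.2.1]octan-6-ium tetrafluoroborate, benzyl exo | C[C@@H]1CC[C@@H]2C[C@H]1[S@@+](Cc1ccc(OCc3ccccc3)cc1)C2(C)C.F[B-](F)(F)F | intermediate
19 | sulfonium ylide of 18 | C[C@@H]1CC[C@@H]2C[C@H]1[S@@+]([CH-]c1ccc(OCc3ccccc3)cc1)C2(C)C | intermediate (not isolated)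
20 | 6-{[4-(allyloxy)-3-(benzyloxy)phenyl]methylidene}-3-(benzyloxy)-5-(diethoxymethyl)cyclohexa-2,4-dien-1-one (o-quinone methide) | CCOC(OCC)C1=CC(OCc2ccccc2)=CC(=O)C1=Cc1ccc(OCC=C)c(OCc2ccccc2)c1 | intermediate (not isolated)
21 | (2S,3S)-3-[4-(allyloxy)-3-(benzyloxy)phenyl]-6-(benzyloxy)-2-[4-(benzyloxy)phenyl]-4-(diethoxymethyl)-2,3-dihydro-1-benzofuran | c9ccccc9COc1ccc([C@H]2Oc3cc(OCc9ccccc9)cc(C(OCC)OCC)c3[C@@H]2c2cc(OCc9ccccc9)c(OCC=C)cc2)cc1 | intermediate
22 | 2-(benzyloxy)-4-P-phenol | c9ccccc9COc1ccc([C@H]2Oc3cc(OCc9ccccc9)cc(C(OCC)OCC)c3[C@@H]2c2cc(OCc9ccccc9)c(O)cc2)cc1 | intermediate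
23 | 3-(benzyloxy)-2-hydroxy-5-P-benzaldehyde | c9ccccc9COc1ccc([C@H]2Oc3cc(OCc9ccccc9)cc(C(OCC)OCC)c3[C@@H]2c2cc(OCc9ccccc9)c(O)c(C=O)c2)cc1 | intermediate
24 | 1,3-bis(benzyloxy)-5-bromobenzene | Brc1cc(OCc2ccccc2)cc(OCc2ccccc2)c1 | starting material
25 | [3,5-bis(benzyloxy)phenyl]magnesium bromide | Br[Mg]c1cc(OCc2ccccc2)cc(OCc2ccccc2)c1 | intermediate (not isolated)
26 | 2-(benzyloxy)-6-{[3,5-bis(benzyloxy)phenyl](hydroxy)methyl}-4-P-phenol (carbinol epimers) | c9ccccc9COc1ccc([C@H]2Oc3cc(OCc9ccccc9)cc(C(OCC)OCC)c3[C@@H]2c2cc(OCc9ccccc9)c(O)c(C(O)c3cc(OCc9ccccc9)cc(OCc9ccccc9)c3)c2)cc1 | intermediate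
27 | 2-(benzyloxy)-6-{[3,5-bis(benzyloxy)phenyl](hydroxy)methyl}-4-P-phenyl tert-butyl carbonate (carbinol epimers) | c9ccccc9COc1ccc([C@H]2Oc3cc(OCc9ccccc9)cc(C(OCC)OCC)c3[C@@H]2c2cc(OCc9ccccc9)c(OC(=O)OC(C)(C)C)c(C(O)c3cc(OCc9ccccc9)cc(OCc9ccccc9)c3)c2)cc1 | intermediate
28 | (1S,4S,5S)-4,7,7-trimethyl-6-thiabicyclo[3.2.1]octane (ent-isothiocineole) | C[C@H]1CC[C@H]2C[C@@H]1SC2(C)C | starting material
29 | (1S,4S,5S)-6-[4-(benzyloxy)benzyl]-4,7,7-trimethyl-6-thiabicyclo[3.2.1]octan-6-ium tetrafluoroborate, benzyl exo | C[C@H]1CC[C@H]2C[C@@H]1[S@+](Cc1ccc(OCc3ccccc3)cc1)C2(C)C.F[B-](F)(F)F | intermediate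
30 | sulfonium ylide of 29 | C[C@H]1CC[C@H]2C[C@@H]1[S@+]([CH-]c1ccc(OCc3ccccc3)cc1)C2(C)C | intermediate (not isolated)
31 | 2-(benzyloxy)-6-{[3,5-bis(benzyloxy)phenyl]methylidene}-4-P-cyclohexa-2,4-dien-1-one (o-quinone methide) | c9ccccc9COc1ccc([C@H]2Oc3cc(OCc9ccccc9)cc(C(OCC)OCC)c3[C@@H]2C2=CC(=Cc3cc(OCc9ccccc9)cc(OCc9ccccc9)c3)C(=O)C(OCc9ccccc9)=C2)cc1 | intermediate (not isolated)
32 | Q-carbaldehyde diethyl acetal | c9ccccc9COc1ccc([C@H]2Oc3cc(OCc9ccccc9)cc(C(OCC)OCC)c3[C@@H]2c2cc(OCc9ccccc9)c3c(c2)[C@@H](c2cc(OCc9ccccc9)cc(OCc9ccccc9)c2)[C@H](c2ccc(OCc9ccccc9)cc2)O3)cc1 | intermediate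
33 | Q-carbaldehyde | c9ccccc9COc1ccc([C@H]2Oc3cc(OCc9ccccc9)cc(C=O)c3[C@@H]2c2cc(OCc9ccccc9)c3c(c2)[C@@H](c2cc(OCc9ccccc9)cc(OCc9ccccc9)c2)[C@H](c2ccc(OCc9ccccc9)cc2)O3)cc1 | intermediate
34 | triethyl phosphonoacetate | CCOC(=O)CP(=O)(OCC)OCC | starting material
35 | ethyl (E)-3-Q-prop-2-enoate | c9ccccc9COc1ccc([C@H]2Oc3cc(OCc9ccccc9)cc(/C=C/C(=O)OCC)c3[C@@H]2c2cc(OCc9ccccc9)c3c(c2)[C@@H](c2cc(OCc9ccccc9)cc(OCc9ccccc9)c2)[C@H](c2ccc(OCc9ccccc9)cc2)O3)cc1 | intermediate
36 | (E)-3-Q-prop-2-en-1-ol | c9ccccc9COc1ccc([C@H]2Oc3cc(OCc9ccccc9)cc(/C=C/CO)c3[C@@H]2c2cc(OCc9ccccc9)c3c(c2)[C@@H](c2cc(OCc9ccccc9)cc(OCc9ccccc9)c2)[C@H](c2ccc(OCc9ccccc9)cc2)O3)cc1 | intermediate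
37 | tert-butyl (E)-3-Q-prop-2-en-1-yl carbonate | c9ccccc9COc1ccc([C@H]2Oc3cc(OCc9ccccc9)cc(/C=C/COC(=O)OC(C)(C)C)c3[C@@H]2c2cc(OCc9ccccc9)c3c(c2)[C@@H](c2cc(OCc9ccccc9)cc(OCc9ccccc9)c2)[C@H](c2ccc(OCc9ccccc9)cc2)O3)cc1 | intermediate
38 | [3,5-bis(benzyloxy)phenyl]acetic acid | OC(=O)Cc1cc(OCc2ccccc2)cc(OCc2ccccc2)c1 | starting material
39 | pentafluorophenyl [3,5-bis(benzyloxy)phenyl]acetate | O=C(Cc1cc(OCc2ccccc2)cc(OCc2ccccc2)c1)Oc1c(F)c(F)c(F)c(F)c1F | intermediate
40 | pentafluorophenyl (2R,3S)-2-[3,5-bis(benzyloxy)phenyl]-3-Q-pent-4-enoate | c9ccccc9COc1ccc([C@H]2Oc3cc(OCc9ccccc9)cc([C@@H](C=C)[C@H](c5cc(OCc9ccccc9)cc(OCc9ccccc9)c5)C(=O)Oc5c(F)c(F)c(F)c(F)c5F)c3[C@@H]2c2cc(OCc9ccccc9)c3c(c2)[C@@H](c2cc(OCc9ccccc9)cc(OCc9ccccc9)c2)[C@H](c2ccc(OCc9ccccc9)cc2)O3)cc1 | intermediate (not isolated)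
41 | (2R,3S)-2-[3,5-bis(benzyloxy)phenyl]-N-methoxy-N-methyl-3-Q-pent-4-enamide | c9ccccc9COc1ccc([C@H]2Oc3cc(OCc9ccccc9)cc([C@@H](C=C)[C@H](c5cc(OCc9ccccc9)cc(OCc9ccccc9)c5)C(=O)N(C)OC)c3[C@@H]2c2cc(OCc9ccccc9)c3c(c2)[C@@H](c2cc(OCc9ccccc9)cc(OCc9ccccc9)c2)[C@H](c2ccc(OCc9ccccc9)cc2)O3)cc1 | intermediate
42 | (2R,3S)-2-[3,5-bis(benzyloxy)phenyl]-3-Q-pent-4-enal | c9ccccc9COc1ccc([C@H]2Oc3cc(OCc9ccccc9)cc([C@@H](C=C)[C@H](c5cc(OCc9ccccc9)cc(OCc9ccccc9)c5)C=O)c3[C@@H]2c2cc(OCc9ccccc9)c3c(c2)[C@@H](c2cc(OCc9ccccc9)cc(OCc9ccccc9)c2)[C@H](c2ccc(OCc9ccccc9)cc2)O3)cc1 | intermediate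
43 | [4-(benzyloxy)phenyl]magnesium bromide (THF solution) | Br[Mg]c1ccc(OCc2ccccc2)cc1 | starting material
44 | (1S,2R,3S)-1-[4-(benzyloxy)phenyl]-2-[3,5-bis(benzyloxy)phenyl]-3-Q-pent-4-en-1-ol | c9ccccc9COc1ccc([C@H]2Oc3cc(OCc9ccccc9)cc([C@@H](C=C)[C@H](c5cc(OCc9ccccc9)cc(OCc9ccccc9)c5)[C@@H](c5ccc(OCc9ccccc9)cc5)O)c3[C@@H]2c2cc(OCc9ccccc9)c3c(c2)[C@@H](c2cc(OCc9ccccc9)cc(OCc9ccccc9)c2)[C@H](c2ccc(OCc9ccccc9)cc2)O3)cc1 | intermediate
45 | (3S,4R,5S)-5-[4-(benzyloxy)phenyl]-4-[3,5-bis(benzyloxy)phenyl]-3-Q-pentane-1,2,5-triol (C2 epimers) | c9ccccc9COc1ccc([C@H]2Oc3cc(OCc9ccccc9)cc([C@@H](C(O)CO)[C@H](c5cc(OCc9ccccc9)cc(OCc9ccccc9)c5)[C@@H](c5ccc(OCc9ccccc9)cc5)O)c3[C@@H]2c2cc(OCc9ccccc9)c3c(c2)[C@@H](c2cc(OCc9ccccc9)cc(OCc9ccccc9)c2)[C@H](c2ccc(OCc9ccccc9)cc2)O3)cc1 | intermediate (not isolated)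
46 | (2S,3R,4S)-4-[4-(benzyloxy)phenyl]-3-[3,5-bis(benzyloxy)phenyl]-4-hydroxy-2-Q-butanal | c9ccccc9COc1ccc([C@H]2Oc3cc(OCc9ccccc9)cc([C@@H](C=O)[C@H](c5cc(OCc9ccccc9)cc(OCc9ccccc9)c5)[C@@H](c5ccc(OCc9ccccc9)cc5)O)c3[C@@H]2c2cc(OCc9ccccc9)c3c(c2)[C@@H](c2cc(OCc9ccccc9)cc(OCc9ccccc9)c2)[C@H](c2ccc(OCc9ccccc9)cc2)O3)cc1 | intermediate (not isolated)
47 | (3S,4R,5S)-5-[4-(benzyloxy)phenyl]-4-[3,5-bis(benzyloxy)phenyl]-3-Q-oxolan-2-ol (anomers) | c9ccccc9COc1ccc([C@H]2Oc3cc(OCc9ccccc9)cc([C@@H]4[C@H](c5cc(OCc9ccccc9)cc(OCc9ccccc9)c5)[C@@H](c5ccc(OCc9ccccc9)cc5)OC4O)c3[C@@H]2c2cc(OCc9ccccc9)c3c(c2)[C@@H](c2cc(OCc9ccccc9)cc(OCc9ccccc9)c2)[C@H](c2ccc(OCc9ccccc9)cc2)O3)cc1 | intermediate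
48 | (1R,2S,3R,4S)-1,4-bis[4-(benzyloxy)phenyl]-3-[3,5-bis(benzyloxy)phenyl]-2-Q-butane-1,4-diol | c9ccccc9COc1ccc([C@H]2Oc3cc(OCc9ccccc9)cc([C@@H]([C@@H](O)c4ccc(OCc9ccccc9)cc4)[C@H](c5cc(OCc9ccccc9)cc(OCc9ccccc9)c5)[C@@H](c5ccc(OCc9ccccc9)cc5)O)c3[C@@H]2c2cc(OCc9ccccc9)c3c(c2)[C@@H](c2cc(OCc9ccccc9)cc(OCc9ccccc9)c2)[C@H](c2ccc(OCc9ccccc9)cc2)O3)cc1 | intermediate
49 | (2R,3S,4R,5S)-2,5-bis[4-(benzyloxy)phenyl]-4-[3,5-bis(benzyloxy)phenyl]-3-Q-oxolane | c9ccccc9COc1ccc([C@H]2Oc3cc(OCc9ccccc9)cc([C@@H]4[C@H](c5cc(OCc9ccccc9)cc(OCc9ccccc9)c5)[C@@H](c5ccc(OCc9ccccc9)cc5)O[C@H]4c4ccc(OCc9ccccc9)cc4)c3[C@@H]2c2cc(OCc9ccccc9)c3c(c2)[C@@H](c2cc(OCc9ccccc9)cc(OCc9ccccc9)c2)[C@H](c2ccc(OCc9ccccc9)cc2)O3)cc1 | intermediate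
50 | target | Oc1ccc([C@H]2Oc3cc(O)cc([C@@H]4[C@H](c5cc(O)cc(O)c5)[C@@H](c5ccc(O)cc5)O[C@H]4c4ccc(O)cc4)c3[C@@H]2c2cc(O)c3c(c2)[C@@H](c2cc(O)cc(O)c2)[C@H](c2ccc(O)cc2)O3)cc1 | target

## Step count and least certain steps

Total: 30 steps. Longest linear sequence: 25 steps (1–4, 7–10, 12–16, 18–22, 24–30, from 1). Steps 5–6, 11, 17 and 23 are side branches.

**Step 7 (key step).** The most likely failure is a change of pathway. The diene can add to the ynone stepwise as a silyl enol ether (conjugate addition) and then close by aldol reaction onto the ketone; that would turn the ketone carbon into a ring carbon and lose the benzophenone. The diene can also be desilylated by adventitious acid before it reacts, and the acetal at the β-carbon slows the cycloaddition sterically. Fallback: the carbon pattern of 13 is reached without any cycloaddition, setting out from aldehyde 3 and coming back at 13. 3,5-Bis(benzyloxy)benzaldehyde F1 is brominated ortho to the formyl group (N-bromosuccinimide) to 2-bromo-3,5-bis(benzyloxy)benzaldehyde F2. F2 is converted into its diethyl acetal F3 (triethyl orthoformate, acid catalyst). Bromine–lithium exchange (n-BuLi, −78 °C) gives aryllithium F4, which adds to 3 to give benzhydrol F5. MnO2 oxidation gives ketone F6, and MgBr2·OEt2 removes only the benzyl group ortho to the carbonyl by chelation to give 13. This fallback leans on the ortho-directing formyl group for regiochemistry, which is why it is held in reserve.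

**Step 12 (and its twin, step 18).** The o-quinone methide may be released out of step with the ylide. If carbonate transfer and elimination run ahead, the quinone methide is lost to self-condensation or to tert-butoxide; if the phenoxide lingers, it can be benzylated by the sulfonium salt; and the strong amide base can drain the ylide by Sommelet–Hauser rearrangement. The acetal beside the exocyclic carbon also slows the addition. Fallback, from 14 back to 21: 14 is converted with p-toluenesulfinic acid (CH2Cl2, 4 Å sieves; the acetal is restored with triethyl orthoformate if exchanged) into rac-5-(benzyloxy)-3-(diethoxymethyl)-2-{[4-(allyloxy)-3-(benzyloxy)phenyl](4-methylbenzenesulfonyl)methyl}phenol F7. F7 and salt 18 are then stirred with Cs2CO3 in CH2Cl2 at room temperature, where slow loss of sulfinate feeds the same quinone methide 20 at low concentration to an ylide formed under carbonate base. The same change applies to step 18.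

**Step 24.** The allyl terminus that must be attacked carries a very large ortho-substituted aryl group, so attack may drift to the unsubstituted terminus (linear product) or the diastereoselectivity may fall. The substrate is also chiral, so one catalyst pairing may be mismatched. Fallback, from 33 (with 38) back to 41, by sigmatropic rearrangement. Still–Gennari olefination of 33 gives methyl (Z)-3-Q-prop-2-enoate F8, and i-Bu2AlH reduces it to (Z)-3-Q-prop-2-en-1-ol F9. Carbodiimide esterification with 38 gives ester F10. KN(SiMe3)2 and Me3SiCl give the (Z)-silyl ketene acetal F11, whose Ireland–Claisen rearrangement through a chair places the two aryl groups in the required relative arrangement. The product is a pair of acids, (2R,3S)-2-[3,5-bis(benzyloxy)phenyl]-3-Q-pent-4-enoic acid F12 and its (2S,3R) isomer F13; they are diastereomers because of the Q group and are separated by chromatography. Amide coupling of F12 with N,O-dimethylhydroxylamine gives 41. The price is the loss of the material that ends as F13.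

**Step 29.** Stereocontrol at the two ether carbons rests on the cation closing trans. A carbinol of the wrong configuration that does not ionise is carried into a cis isomer, prolonged acid can epimerise the product, and the benzylic cations can be captured by a neighbouring bis(benzyloxy)phenyl ring to give an indane. Fallback, from 47 (with 43) back to 49, forming the C2–aryl bond on a ring that is already closed. Lactol 47 and benzenesulfinic acid (CaCl2, CH2Cl2) give the 2-(phenylsulfonyl)oxolane F14. Bis[4-(benzyloxy)phenyl]zinc F15, made from 43 and ZnBr2, displaces the sulfone through the cyclic oxocarbenium ion. The aryl group should enter anti to the two cis aryl groups on the ring, giving 49 without any ionisation of a benzylic ether.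

**Step 30.** Ten benzyl ethers must go while three benzylic ring C–O bonds stay; over-reduction would open a dihydrobenzofuran or the oxolane, and partially benzylated material may precipitate and stall. Fallback, from 49 to 50 directly, by Lewis-acid debenzylation with BCl3 in the presence of pentamethylbenzene as cation trap in CH2Cl2 at −78 °C. It makes no new intermediate; it exposes the ring ethers to a Lewis acid at low temperature and is therefore second choice.

## Further compounds

F1 | step 7 | 3,5-bis(benzyloxy)benzaldehyde | O=Cc1cc(OCc2ccccc2)cc(OCc2ccccc2)c1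
F2 | step 7 | 2-bromo-3,5-bis(benzyloxy)benzaldehyde | O=Cc1cc(OCc2ccccc2)cc(OCc2ccccc2)c1Br
F3 | step 7 | 1,5-bis(benzyloxy)-2-bromo-3-(diethoxymethyl)benzene | CCOC(OCC)c1cc(OCc2ccccc2)cc(OCc2ccccc2)c1Br
F4 | step 7 | [2,4-bis(benzyloxy)-6-(diethoxymethyl)phenyl]lithium | CCOC(OCC)c1cc(OCc2ccccc2)cc(OCc2ccccc2)c1[Li]
F5 | step 7 | rac-[4-(allyloxy)-3-(benzyloxy)phenyl][2,4-bis(benzyloxy)-6-(diethoxymethyl)phenyl]methanol | CCOC(OCC)c1cc(OCc2ccccc2)cc(OCc2ccccc2)c1C(O)c1ccc(OCC=C)c(OCc2ccccc2)c1
F6 | step 7 | [4-(allyloxy)-3-(benzyloxy)phenyl][2,4-bis(benzyloxy)-6-(diethoxymethyl)phenyl]methanone | CCOC(OCC)c1cc(OCc2ccccc2)cc(OCc2ccccc2)c1C(=O)c1ccc(OCC=C)c(OCc2ccccc2)c1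
F7 | step 12 | rac-5-(benzyloxy)-3-(diethoxymethyl)-2-{[4-(allyloxy)-3-(benzyloxy)phenyl](4-methylbenzenesulfonyl)methyl}phenol | CCOC(OCC)c1cc(OCc2ccccc2)cc(O)c1C(c1ccc(OCC=C)c(OCc2ccccc2)c1)S(=O)(=O)c1ccc(C)cc1
F8 | step 24 | methyl (Z)-3-Q-prop-2-enoate | c9ccccc9COc1ccc([C@H]2Oc3cc(OCc9ccccc9)cc(/C=C\C(=O)OC)c3[C@@H]2c2cc(OCc9ccccc9)c3c(c2)[C@@H](c2cc(OCc9ccccc9)cc(OCc9ccccc9)c2)[C@H](c2ccc(OCc9ccccc9)cc2)O3)cc1
F9 | step 24 | (Z)-3-Q-prop-2-en-1-ol | c9ccccc9COc1ccc([C@H]2Oc3cc(OCc9ccccc9)cc(/C=C\CO)c3[C@@H]2c2cc(OCc9ccccc9)c3c(c2)[C@@H](c2cc(OCc9ccccc9)cc(OCc9ccccc9)c2)[C@H](c2ccc(OCc9ccccc9)cc2)O3)cc1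
F10 | step 24 | (Z)-3-Q-prop-2-en-1-yl [3,5-bis(benzyloxy)phenyl]acetate | c9ccccc9COc1ccc([C@H]2Oc3cc(OCc9ccccc9)cc(/C=C\COC(=O)Cc5cc(OCc9ccccc9)cc(OCc9ccccc9)c5)c3[C@@H]2c2cc(OCc9ccccc9)c3c(c2)[C@@H](c2cc(OCc9ccccc9)cc(OCc9ccccc9)c2)[C@H](c2ccc(OCc9ccccc9)cc2)O3)cc1
F11 | step 24 | (Z)-silyl ketene acetal of F10 (aryl cis to the silyloxy group) | c9ccccc9COc1ccc([C@H]2Oc3cc(OCc9ccccc9)cc(/C=C\CO/C(O[Si](C)(C)C)=C/c5cc(OCc9ccccc9)cc(OCc9ccccc9)c5)c3[C@@H]2c2cc(OCc9ccccc9)c3c(c2)[C@@H](c2cc(OCc9ccccc9)cc(OCc9ccccc9)c2)[C@H](c2ccc(OCc9ccccc9)cc2)O3)cc1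
F12 | step 24 | (2R,3S)-2-[3,5-bis(benzyloxy)phenyl]-3-Q-pent-4-enoic acid | c9ccccc9COc1ccc([C@H]2Oc3cc(OCc9ccccc9)cc([C@@H](C=C)[C@H](c5cc(OCc9ccccc9)cc(OCc9ccccc9)c5)C(=O)O)c3[C@@H]2c2cc(OCc9ccccc9)c3c(c2)[C@@H](c2cc(OCc9ccccc9)cc(OCc9ccccc9)c2)[C@H](c2ccc(OCc9ccccc9)cc2)O3)cc1
F13 | step 24 | (2S,3R)-2-[3,5-bis(benzyloxy)phenyl]-3-Q-pent-4-enoic acid | c9ccccc9COc1ccc([C@H]2Oc3cc(OCc9ccccc9)cc([C@H](C=C)[C@@H](c5cc(OCc9ccccc9)cc(OCc9ccccc9)c5)C(=O)O)c3[C@@H]2c2cc(OCc9ccccc9)c3c(c2)[C@@H](c2cc(OCc9ccccc9)cc(OCc9ccccc9)c2)[C@H](c2ccc(OCc9ccccc9)cc2)O3)cc1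
F14 | step 29 | (3S,4R,5S)-5-[4-(benzyloxy)phenyl]-4-[3,5-bis(benzyloxy)phenyl]-2-(phenylsulfonyl)-3-Q-oxolane (C2 epimers) | c9ccccc9COc1ccc([C@H]2Oc3cc(OCc9ccccc9)cc([C@@H]4[C@H](c5cc(OCc9ccccc9)cc(OCc9ccccc9)c5)[C@@H](c5ccc(OCc9ccccc9)cc5)OC4S(=O)(=O)c4ccccc4)c3[C@@H]2c2cc(OCc9ccccc9)c3c(c2)[C@@H](c2cc(OCc9ccccc9)cc(OCc9ccccc9)c2)[C@H](c2ccc(OCc9ccccc9)cc2)O3)cc1
F15 | step 29 | bis[4-(benzyloxy)phenyl]zinc | c1ccccc1COc1ccc([Zn]c2ccc(OCc3ccccc3)cc2)cc1
F0 | step 30 | none | none
A1 | alternative 1 | deca-O-methyl derivative of the target | COc1ccc([C@H]2Oc3cc(OC)cc([C@@H]4[C@H](c5cc(OC)cc(OC)c5)[C@@H](c5ccc(OC)cc5)O[C@H]4c4ccc(OC)cc4)c3[C@@H]2c2cc(OC)c3c(c2)[C@@H](c2cc(OC)cc(OC)c2)[C@H](c2ccc(OC)cc2)O3)cc1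
A2 | alternative 2 | trans-4-[3,5-bis(mesyloxy)phenyl]-3-(3,5-dimethoxyphenyl)-2,5-bis(4-methoxyphenyl)-4,5-dihydrofuran | COc1ccc(cc1)C1=C(c2cc(OC)cc(OC)c2)[C@H](c2cc(OS(C)(=O)=O)cc(OS(C)(=O)=O)c2)[C@@H](c2ccc(OC)cc2)O1
A3 | alternative 3 | methyl 2-[2-(4-benzyloxy-3-methoxybenzoyl)-3,5-dimethoxyphenyl]acetate | COC(=O)Cc1cc(OC)cc(OC)c1C(=O)c1ccc(OCc2ccccc2)c(OC)c1
A4 | alternative 3 | 3,5-dimethoxybenzyne | COC1=CC(OC)=CC#C1
A5 | alternative 3 | methyl 3-[4-(benzyloxy)-3-methoxyphenyl]-3-oxopropanoate | COC(=O)CC(=O)c1ccc(OCc2ccccc2)c(OC)c1
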